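All constants are invented; the result is computed.

An integration gives you yields, not a reason, so reckon before you run.

| setting | ochre | amber | grey | green |
|---|---|---|---|---|
| Q | 20 mM | 20 mM (fed, over 4.80 h) | 20 mM | 20 mM |
| J | 20.0 mM | 20.0 mM | 20.0 mM | 20.0 mM (fed, over 4.80 h) |
| G | 1.0 mM | 1.0 mM | 1.0 mM | 1.0 mM |
| D | 0.20 mM | 0.20 mM | 0.20 mM | 0.20 mM |
| remark | one stirred flow tank at steady state, fed with the mixture as stated, mean residence time 6.0 h | a stirred flask in which Q is dosed at a steady rate over 4.80 h without added volume, worked up at 6.0 h | everything together in a closed stirred flask, run for 6.0 h | all but J at the start; J goes in evenly over 4.80 h, the run ends at 6.0 h |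
| time |  | 6.0 h | 6.0 h | 6.0 h |

    Q + G → G + Z (k1 = 5.5 /M/min)
    J + D + Z → D + L (k2 = 8200 /M²/min)
    Z → X (k3 = 0.0053 /min)

- the set-up with the highest amount of L at the outlet or at the end, in percent of the Q put in ("none" if the first two lie within 2 percentage points) (ochre / amber / grey / green / none)
- amount of L at the outlet or at the end, in percent of the Q put in, ochre
- amount of L at the outlet or at the end, in percent of the Q put in, amber
- amount of L at the outlet or at the end, in percent of the Q put in, grey
- amount of L at the outlet or at the end, in percent of the Q put in, green

- the stated concentrations are those of everything mixed, before any reaction; amounts are the same in each set-up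
- the feed brings no volume worth counting
- run time (amber): 6.0 h

Z stands at a fork: with J and D it goes on to L, and alone it falls to X. Take the pseudo-first-order constant of the L road, the L-step constant times [J][D], and divide it by the constant of the X road. With J at its charge this gives 6.19, and that is the fork ratio, the selectivity factor: Z going to L for each Z going to X. At fixed [D] it falls in step with [J].

My working guess for grey, ochre and amber is [J] at half its charge, which sends 75.6% of Z to L. Does that one number rank the set-ups? No, since it is the same for these three. Q needs a second number, the catalysed turnover over the run, 1.98. That number converts 86.2% of Q in closed grey and 66.4% in the tank ochre; amber, where Q is dosed, also needs the dosing time, and I get 66.2% there. So I reckon 65.1% for grey, 50.2% for ochre and 50.1% for amber. Green converts Q as grey does, but J is dosed, so [J] climbs from nothing and I take a quarter of its charge on average, giving 52.4%. My pick is grey.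

The forecast also names grey, with 45.7% for ochre, 47% for amber, 64% for grey and 53.5% for green, holding that “having all the Q and J present from the start gives the fastest, most selective conversion”. My ochre and amber figures stand higher than its own.

The run agrees with the forecast on grey, giving 45.7% for ochre, 47.0% for amber, 64.1% for grey and 53.5% for green. In grey at 6.00 h, the L road outruns the X road 2.2 to one, and the fork ratio with 36% of the J charge still there is 2.23. In the neighbour of grey charged with 5.0 mM of J, the fork ratio starts at 1.55, lower than grey's, and that flask ends with 23.2% of L against 42.3% of X.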